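The ratio of target to intermediate at the last reading of the oak run, 0.0957 at 80.0 s, is the number I built on, since it says what had become of intermediate in that flask. The new flasks differ from oak in their charges and their time.

| flask | substrate | reagent | remark | time |
|---|---|---|---|---|
| oak | 6.7 mM | 9 mM | run made earlier |  |
| dawn | 10 mM | 9.00 mM |  | 4.0 min |
| dusk | 10 mM | 14.0 mM |  | 4.0 min |
| midnight | 10 mM | 20.0 mM |  | 4.0 min |

- oak (time / s: intermediate / %, target / %, substrate / %): 10.0: 59.4, 0.1, 39.4; 12.0: 66.7, 0, 31.9; 20.0: 81.9, 1.3, 15.5; 30.0: 92.0, 2.4, 5.6; 50.0: 94.1, 5.6, 0.4; 80.0: 92.0, 8.8, 0.2

(each reading ± 0.5 percentage points)

- a reading or a percentage of target counts all its forms, free or not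

- which of these there is most of at the end, counted by the substrate in it, dawn (substrate / intermediate / target)
- which of these there is most of at the end, counted by the substrate in it, dusk (substrate / intermediate / target)
- which of these there is most of at the end, counted by the substrate in it, midnight (substrate / intermediate / target)
- the largest of these amounts at the end, in percent of the substrate charged, dawn
- the largest of these amounts at the end, in percent of the substrate charged, dusk
- the largest of these amounts at the end, in percent of the substrate charged, midnight

I followed one molecule of substrate. In the first instants it waits to become intermediate: oak's readings give a mean lifetime τ of 10.7 s at 20.0 s and 10.7 s at 10.0 s, a steady first-order fall, and that lifetime is far shorter than the 4.0 min of the new flasks. I assumed this step takes no reagent, which oak can't prove, as its reagent was never read.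

Through the middle the molecule sits as intermediate and meets reagent. Oak's final readings, over 80.0 s less τ, give a hazard h of 0.0791 /min, the chance per minute that an intermediate molecule turns to target at 9 mM of reagent. It is a pseudo-first-order constant, and I scaled it in proportion to reagent.

At the end, the surviving share is the exponential of minus the scaled h times the time less τ. With reagent held at its charge, I got 73.9% intermediate for dawn, 62.5% for dusk and 51.1% for midnight. Each target takes one reagent, though, about 4.89 mM of midnight's 20.0 mM, so I expected figures a little higher. I committed to intermediate in all three, narrowly at midnight.

The forecast read substrate's fall in oak as going on “even as reagent drops from 9 to about 2.3 mM”, where I took no reagent from that step. It gave intermediate at 87% for dawn, intermediate at 73% for dusk and target at 53% for midnight.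

The flasks ended with intermediate at 77.4% in dawn, intermediate at 67.0% in dusk and intermediate at 56.1% in midnight.

    crystals ⇌ target, rate k1*(cs1 - [target]) while solid is left; crystals form when [target] > cs1 (solubility = 4.00 mM, k = 0.469 /s)
    substrate → intermediate (k = 0.0924 /s)
    reagent + intermediate → target (k = 0.144 /M/s)

Midnight ended with 56.1% intermediate against 77.4% at dawn's reagent, and the difference in concentration of reagent is the main reason for that gap. My midnight figure of 51.1% from h held reagent at its charge. The midnight flask run with reagent so held ends at 51.7% intermediate, not 56.1%, so the falling level of reagent is a part of what separates my figure from the flask.

For the dawn flask with 36 mM of reagent, h gives a surviving share of 29.8% as intermediate, which I read as 70.2% target in that flask. The computed flask ends with 34.8% intermediate, and target holds most, at 65.2% with crystals counted.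

(The runs stem from a simulated flask on assumed constants; noise was put on by code.)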